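## Plan

- **Numbering and feature.** Carbons are C1–C20 in target-SMILES order. C8 is a quaternary bridgehead of the bicyclo[2.2.1]heptane (five-membered rings C4–C5–C6–C7–C8 and C6–C7–C8–C19–C20). It carries the C9–C10 chain and lies between C4 and C19, which is the pattern left when C19 of a 2-alkyl-2-norbornyl cation shifts from C4 to C8.
- **Cuts, latest first.** C13–Br and C20–OH (back to an axial C13 carbinol and a C20 ketone); C16–C17 (methyl onto a C16 ketone); C18–C19 (aldol); C10–C11 (alkylation of a 2-methylcyclohexane-1,3-dione unit); C2–C4 (isopropyl); then C8–C19, traced by the 1,2-shift back to C4–C19 of a norbornan-2-ol made from (1S,4S)-norbornane-2,5-dione.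
- **Forward order.** Chain onto one carbonyl of the dione; shift to the 1-substituted norbornane (ring C6–C7–C8–C19–C20 arises); isopropyl at C4; ring C joined through C10–C11; ring B closed by aldol condensation; then C16 carbinol, enone reduction, bromide, C20 alcohol.
- **Stereochemistry.** C6 from the dione; C8 by the cage and the C4 oxygen by exo capture in the shift; C4 by exo hydrogenation; C11 and C13 by CBS desymmetrisation; C16 by methyl addition anti to the axial C11 methyl; C18 by dissolving-metal reduction; C19 by equilibration; C13–Br by SN2 inversion; C20 by exo hydride.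
- **Chain terminus.** C10 is carried as chloride, not as an ether: an ether oxygen five atoms from C4 would trap the rearranged cation as a tetrahydrofuran.

Key step: step 4

Remark (assumption): in step 15 the (S)-CBS catalyst is taken to give the (3R) carbinol with hydride anti to the larger C2 substituent (usual CBS model, quaternary carbon as large group); if the sense proves opposite, the (R)-catalyst is used.

Remark (names): norbornanes are numbered as norbornan-2-ones (C2 = C20, C4 = C8, C5 = C4 of the target). R = 2-(2,2-ethylenedioxy-5-endo-isopropylbicyclo[2.2.1]hept-4-yl)ethyl. "Tetracycle" means the ring system of the target. Compounds 1, 2, 12, 16 and 17 are purchased.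

## Route

Step 1
Reactants: 1 (1S,4S)-bicyclo[2.2.1]heptane-2,5-dione; 2 vinylmagnesium bromide
Product: 3 5-endo-hydroxy-5-exo-vinylbicyclo[2.2.1]heptan-2-one
Conditions: CeCl3 (anhydrous), THF, −78 °C; 2 (0.95 equiv) added slowly; aq. NH4Cl
Reagents that add atoms: vinylmagnesium bromide (2), C=C[Mg]Br
Why: Organocerium 1,2-addition to one of the two homotopic carbonyls of the C2-symmetric dione (no regiochemical choice; a slight deficit of reagent limits bis-addition and unreacted 1 can be recycled), with attack from the exo face so that vinyl is exo and hydroxyl endo at the future C8.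

Step 2
Reactants: 3
Product: 5 5-endo-hydroxy-5-exo-(2-hydroxyethyl)bicyclo[2.2.1]heptan-2-one, via pinacol alkylboronate 4 (not isolated)
Conditions: pinacolborane, RhCl(PPh3)3 (cat.), THF, rt; then 30% H2O2, aq. NaOH, 0 °C
Reagents that add atoms: hydrogen peroxide, OO
Why: Rh-catalysed anti-Markovnikov hydroboration of the terminal alkene, which is much faster than hydroboration of the ketone, followed by oxidation of the C–B bond.

Step 3
Reactants: 5
Product: 6 5-exo-(2-chloroethyl)-5-endo-hydroxybicyclo[2.2.1]heptan-2-one
Conditions: PPh3, N-chlorosuccinimide, CH2Cl2, 0 °C → rt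
Reagents that add atoms: N-chlorosuccinimide, O=C1CCC(=O)N1Cl
Why: Appel-type chlorination: only the primary alcohol forms the oxyphosphonium and is displaced by chloride (SN2), the tertiary carbinol being too hindered.

Step 4
Reactants: 6
Product: 7 5-exo-acetoxy-4-(2-chloroethyl)bicyclo[2.2.1]heptan-2-one
Conditions: AcOH, H2SO4 (cat.), 45 °C
Reagents that add atoms: acetic acid, CC(=O)O
Why: Protonation and loss of water give the tertiary 2-alkyl-2-norbornyl cation at C8; the C4–C19 σ bond, aligned with the empty orbital on the endo face, shifts to C8 through the C19-bridged ion (Wagner–Meerwein 1,2-alkyl shift), and acetic acid captures C4 from the exo face, anti to the bridging carbon. The closest precedent is the acid-mediated conversion of camphene and 2-alkylnorbornan-2-ols into isobornyl-type (1-alkyl-exo-2-norbornyl) esters. The new five-membered ring C6–C7–C8–C19–C20 is closed by this suprafacial 1,2-shift itself, through a three-centre bridged ion, while the old ring C4–C5–C6–C20–C19 opens, so the bicyclo[2.2.1] frame is kept. C8 is fixed by the cage (C19 can only bond on the endo face, so its configuration follows from C6) and C4 by exo capture. The step needs migration of C19 rather than hydride shifts: the 6,2-hydride shift of the new cation would place charge on C19 next to the C20 carbonyl and is therefore disfavoured, and 3,2-shifts are slow. Tertiary acetate and alkenes formed on the way re-ionise whereas the secondary exo-acetate does not, so the mixture should drain to 7, and the solvent outcompetes the remote chlorine as nucleophile.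

Step 5
Reactants: 7
Product: 8 5-exo-acetoxy-4-(2-chloroethyl)-2,2-ethylenedioxybicyclo[2.2.1]heptane
Conditions: TMSOCH2CH2OTMS, TMSOTf (cat.), CH2Cl2, −78 → −20 °C
Reagents that add atoms: 1,2-bis(trimethylsilyloxy)ethane, C[Si](C)(C)OCCO[Si](C)(C)C
Why: TMSOTf-catalysed ketalisation with the bis-silyl ether masks the C20 ketone under aprotic conditions, so the acetate is not transesterified and the two oxygenated carbons stay differentiated.

Step 6
Reactants: 8
Product: 9 4-(2-chloroethyl)-2,2-ethylenedioxybicyclo[2.2.1]heptan-5-exo-ol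
Conditions: DIBAL-H (2.5 equiv), CH2Cl2, −78 °C; Rochelle salt
Reagents that add atoms: none
Why: Reductive cleavage of the acetate at −78 °C with cold hydrolysis of the aluminium alkoxide, so that no free alkoxide can displace the chloride four atoms away (a risk of basic methanolysis).

Step 7
Reactants: 9
Product: 10 4-(2-chloroethyl)-2,2-ethylenedioxybicyclo[2.2.1]heptan-5-one
Conditions: TPAP (cat.), NMO, 4 Å MS, CH2Cl2, rt
Reagents that add atoms: none
Why: Ley–Griffith oxidation of the hindered secondary alcohol under neutral conditions that keep the ketal.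

Step 8
Reactants: 10
Product: 11 4-(2-chloroethyl)-2,2-ethylenedioxybicyclo[2.2.1]hept-5-en-5-yl trifluoromethanesulfonate
Conditions: KHMDS, THF, −78 °C; PhNTf2, −78 → 0 °C
Reagents that add atoms: N-phenylbis(trifluoromethanesulfonimide), O=S(=O)(N(c1ccccc1)S(=O)(=O)C(F)(F)F)C(F)(F)F
Why: Enolisation can only occur toward C5 (C8 is quaternary), and O-sulfonylation of the potassium enolate gives the enol triflate.

Step 9
Reactants: 11; 12 isopropenylboronic acid pinacol ester
Product: 13 4-(2-chloroethyl)-2,2-ethylenedioxy-5-isopropenylbicyclo[2.2.1]hept-5-ene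
Conditions: Pd(PPh3)4 (cat.), K3PO4, dioxane/H2O, 80 °C
Reagents that add atoms: isopropenylboronic acid pinacol ester (12), CC(=C)B1OC(C)(C)C(C)(C)O1
Why: Suzuki–Miyaura coupling of the alkenyl triflate with the alkenylboronate; the unactivated primary chloride does not undergo oxidative addition with this catalyst.

Step 10
Reactants: 13
Product: 14 4-(2-chloroethyl)-2,2-ethylenedioxy-5-endo-isopropylbicyclo[2.2.1]heptane
Conditions: H2 (1 atm), 10% Pd/C, EtOAc, rt
Reagents that add atoms: none
Why: Heterogeneous hydrogenation of the diene delivers hydrogen to C4 of the norbornene from the exo face whichever alkene is reduced first, so the isopropyl group ends endo; chloride and ketal are inert.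

Step 11
Reactants: 14
Product: 15 2,2-ethylenedioxy-4-(2-iodoethyl)-5-endo-isopropylbicyclo[2.2.1]heptane
Conditions: NaI, butanone, reflux
Reagents that add atoms: sodium iodide, [Na+].[I-]
Why: Finkelstein halide exchange (SN2) driven by precipitation of sodium chloride.

Step 12
Reactants: 16 2-methylcyclohexane-1,3-dione; 17 1,1-dimethylhydrazine
Product: 18 3-(2,2-dimethylhydrazinylidene)-2-methylcyclohexan-1-one
Conditions: TsOH (cat.), benzene, reflux (Dean–Stark)
Reagents that add atoms: 1,1-dimethylhydrazine (17), CN(C)N
Why: Condensation of one carbonyl with the hydrazine gives the mono-hydrazone (in equilibrium with its ene-hydrazine tautomer).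

Step 13
Reactants: 15; 18
Product: 19 3-(2,2-dimethylhydrazinylidene)-2-methyl-2-R-cyclohexan-1-one (both C11 epimers)
Conditions: 18, KH, THF, 0 °C; then 15, 0 °C → rt
Reagents that add atoms: 3-(2,2-dimethylhydrazinylidene)-2-methylcyclohexan-1-one (18), CC1C(=O)CCCC1=NN(C)C
Why: C-alkylation of the potassium aza-enolate of the keto-hydrazone with an unactivated primary iodide (the hydrazone route to 2,2-disubstituted cyclohexane-1,3-diones, which avoids the O-alkylation of the parent dione); the C11 epimers converge in step 14.

Step 14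
Reactants: 19
Product: 20 2-methyl-2-R-cyclohexane-1,3-dione
Conditions: Cu(OAc)2, THF/H2O, rt
Reagents that add atoms: water, O
Why: Cu(II)-assisted hydrolysis of the dimethylhydrazone near neutral pH frees the second carbonyl without touching the dioxolane and leaves C11 prochiral between two diastereotopic carbonyls.

Step 15
Reactants: 20
Product: 21 (2R,3R)-3-hydroxy-2-methyl-2-R-cyclohexan-1-one
Conditions: (S)-Me-CBS (0.2 equiv), BH3·SMe2 (0.6 equiv), THF, −20 °C; MeOH
Reagents that add atoms: none
Why: Corey–Bakshi–Shibata reduction used as a diastereotopic-group-selective desymmetrisation of a 2,2-disubstituted cyclohexane-1,3-dione: the catalyst fixes the carbinol configuration at C13 and hydride enters anti to the larger C11 substituent, so the quaternary C11 and the C13 hydroxyl (cis to the C10 chain, later axial) are set together.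

Step 16
Reactants: 21
Product: 22 acetate of 21 (C13 acetate; C18 ketone; C20 ketal)
Conditions: Ac2O, DMAP (cat.), pyridine, rt
Reagents that add atoms: acetic anhydride, CC(=O)OC(C)=O
Why: DMAP-catalysed acetylation masks the β-hydroxy ketone against retro-aldol cleavage and against the later oxidation; the α-carbon is quaternary, so no elimination is possible.

Step 17
Reactants: 22
Product: 25 tetracyclic enone acetate (C18=C19 conjugated to the C20 ketone; C13 acetate), via diketone 23 (not isolated), via ketol 24 (not isolated)
Conditions: 1 M HCl, THF, 40 °C; then TsOH (cat.), toluene, reflux (Dean–Stark)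
Reagents that add atoms: water, O
Why: Acid hydrolysis of the dioxolane, then acid-catalysed intramolecular aldol condensation (second stage of a Robinson annulation, 6-enolexo): the C20 enol can only form toward C19 and the only ketone within reach of a six-membered closure is C18, so ring B closes and dehydration gives the conjugated enone.

Step 18
Reactants: 25
Product: 27 tetracyclic ene-dione acetate (C16 and C20 ketones across C18=C19), via C16 tert-butyl peroxide 26 (not isolated)
Conditions: Pd(OH)2/C (cat.), t-BuOOH, K2CO3, CH2Cl2, 4 °C → rt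
Reagents that add atoms: tert-butyl hydroperoxide, CC(C)(C)OO
Why: Pd(OH)2/t-BuOOH γ-oxidation of an α,β-enone to the ene-1,4-dione through the allylic peroxide; C16 is the only allylic position that carries hydrogen, C8 and C11 being quaternary.

Step 19
Reactants: 27
Product: 28 tetracyclic 16-hydroxy-16-methyl enone acetate (C16 hydroxyl syn to the C11 methyl)
Conditions: MeMgBr (1.2 equiv), CeCl3, THF, −78 °C; aq. NH4Cl
Reagents that add atoms: methylmagnesium bromide, C[Mg]Br
Why: Cerium-modified Grignard 1,2-addition to the C16 carbonyl, which has an unbranched α-CH2 and can twist out of conjugation, in preference to the C20 carbonyl held in the bicycle between the bridgehead C6 and C19; the nucleophile enters on the face opposite the axial C11 methyl, which sets C16.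

Step 20
Reactants: 28
Product: 30 saturated 13,16-diol 20-ketone (trans B/C; C18 exo on the norbornane), via C19-epimeric diol ketone 29 (not isolated)
Conditions: LiHMDS (1.1 equiv), THF, −78 °C; Li, NH3(l)/THF, t-BuOH (2 equiv), −78 °C; solid NH4Cl; then NaOMe (cat.), MeOH, rt
Reagents that add atoms: none
Why: Dissolving-metal (Birch-type) reduction of the enone on its pre-formed C16 alkoxide, which is a poor leaving group and no internal proton source: the C18 carbanion is protonated axially to give the trans B/C fusion, the acetate is cleaved reductively, and methoxide then equilibrates C19 through the C20 enolate to the less strained exo-fused ketone.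

Step 21
Reactants: 30
Product: 31 13-bromo-16-hydroxy 20-ketone (equatorial bromide)
Conditions: CBr4, PPh3, CH2Cl2, 0 → 40 °C
Reagents that add atoms: carbon tetrabromide, BrC(Br)(Br)Br
Why: Appel bromination of the axial neopentylic C13 carbinol with inversion (SN2 on the oxyphosphonium), the reaction type used to place equatorial bromine next to a quaternary carbon in trans-fused rings of brominated terpenoids; the tertiary C16 hydroxyl is too hindered to be activated and the ketone is inert.

Step 22
Reactants: 31
Product: 32 CNP0295684.1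
Conditions: NaBH4, MeOH, −20 → 0 °C
Reagents that add atoms: none
Why: Borohydride attacks the norbornanone from the exo face (the endo face is screened by the C5 endo hydrogen and the endo isopropyl at C4), giving the endo C20 alcohol; the secondary bromide is untouched.

## Compound list

1 | (1S,4S)-bicyclo[2.2.1]heptane-2,5-dione | O=C1C[C@@H]2C[C@H]1CC2=O | starting material
2 | vinylmagnesium bromide | C=C[Mg]Br | starting material
3 | 5-endo-hydroxy-5-exo-vinylbicyclo[2.2.1]heptan-2-one | O[C@@]1(C=C)C[C@@H]2C[C@H]1CC2=O | intermediate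
4 | pinacol boronate of 3 (B on the terminal carbon of the chain) | O[C@@]1(CCB3OC(C)(C)C(C)(C)O3)C[C@@H]2C[C@H]1CC2=O | intermediate (not isolated)
5 | 5-endo-hydroxy-5-exo-(2-hydroxyethyl)bicyclo[2.2.1]heptan-2-one | O[C@@]1(CCO)C[C@@H]2C[C@H]1CC2=O | intermediate
6 | 5-exo-(2-chloroethyl)-5-endo-hydroxybicyclo[2.2.1]heptan-2-one | O[C@@]1(CCCl)C[C@@H]2C[C@H]1CC2=O | intermediate
7 | 5-exo-acetoxy-4-(2-chloroethyl)bicyclo[2.2.1]heptan-2-one | CC(=O)O[C@H]1C[C@H]2C[C@]1(CCCl)CC2=O | intermediate
8 | 5-exo-acetoxy-4-(2-chloroethyl)-2,2-ethylenedioxybicyclo[2.2.1]heptane | CC(=O)O[C@H]1C[C@H]2C[C@]1(CCCl)CC23OCCO3 | intermediate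
9 | 4-(2-chloroethyl)-2,2-ethylenedioxybicyclo[2.2.1]heptan-5-exo-ol | O[C@H]1C[C@H]2C[C@]1(CCCl)CC23OCCO3 | intermediate
10 | 4-(2-chloroethyl)-2,2-ethylenedioxybicyclo[2.2.1]heptan-5-one | O=C1C[C@H]2C[C@]1(CCCl)CC23OCCO3 | intermediate
11 | 4-(2-chloroethyl)-2,2-ethylenedioxybicyclo[2.2.1]hept-5-en-5-yl trifluoromethanesulfonate | O=S(=O)(OC1=C[C@H]2C[C@]1(CCCl)CC23OCCO3)C(F)(F)F | intermediate
12 | isopropenylboronic acid pinacol ester | CC(=C)B1OC(C)(C)C(C)(C)O1 | starting material
13 | 4-(2-chloroethyl)-2,2-ethylenedioxy-5-isopropenylbicyclo[2.2.1]hept-5-ene | CC(=C)C1=C[C@H]2C[C@]1(CCCl)CC23OCCO3 | intermediate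
14 | 4-(2-chloroethyl)-2,2-ethylenedioxy-5-endo-isopropylbicyclo[2.2.1]heptane | CC(C)[C@@H]1C[C@H]2C[C@]1(CCCl)CC23OCCO3 | intermediate
15 | 2,2-ethylenedioxy-4-(2-iodoethyl)-5-endo-isopropylbicyclo[2.2.1]heptane | CC(C)[C@@H]1C[C@H]2C[C@]1(CCI)CC23OCCO3 | intermediate
16 | 2-methylcyclohexane-1,3-dione | CC1C(=O)CCCC1=O | starting material
17 | 1,1-dimethylhydrazine | CN(C)N | starting material
18 | 3-(2,2-dimethylhydrazinylidene)-2-methylcyclohexan-1-one | CC1C(=O)CCCC1=NN(C)C | intermediate
19 | 3-(2,2-dimethylhydrazinylidene)-2-methyl-2-R-cyclohexan-1-one (both C11 epimers; C=N geometry not defined) | CC(C)[C@@H]1C[C@H]2C[C@]1(CCC4(C)C(=O)CCCC4=NN(C)C)CC23OCCO3 | intermediate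
20 | 2-methyl-2-R-cyclohexane-1,3-dione | CC(C)[C@@H]1C[C@H]2C[C@]1(CCC4(C)C(=O)CCCC4=O)CC23OCCO3 | intermediate
21 | (2R,3R)-3-hydroxy-2-methyl-2-R-cyclohexan-1-one | CC(C)[C@@H]1C[C@H]2C[C@]1(CC[C@]4(C)[C@H](O)CCCC4=O)CC23OCCO3 | intermediate
22 | acetate of 21 | CC(C)[C@@H]1C[C@H]2C[C@]1(CC[C@]4(C)[C@H](OC(C)=O)CCCC4=O)CC23OCCO3 | intermediate
23 | 22 with the C20 ketone unmasked (C18,C20-diketone) | CC(C)[C@@H]1C[C@H]2C[C@]1(CC[C@]4(C)[C@H](OC(C)=O)CCCC4=O)CC2=O | intermediate (not isolated)
24 | tetracyclic aldol adduct, 18-hydroxy-20-ketone 13-acetate (C18 and C19 not defined) | CC(C)[C@@H]1C[C@H]2C[C@@]13CC[C@]4(C)[C@H](OC(C)=O)CCCC4(O)C3C2=O | intermediate (not isolated)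
25 | tetracyclic enone: C18=C19, C20 ketone, C13 acetate | CC(C)[C@@H]1C[C@H]2C[C@@]13CC[C@]4(C)[C@H](OC(C)=O)CCCC4=C3C2=O | intermediate
26 | 16-(tert-butylperoxy) derivative of 25 (C16 not defined) | CC(C)[C@@H]1C[C@H]2C[C@@]13CC[C@]4(C)[C@H](OC(C)=O)CCC(OOC(C)(C)C)C4=C3C2=O | intermediate (not isolated)
27 | tetracyclic ene-dione: C16 and C20 ketones, C18=C19, C13 acetate | CC(C)[C@@H]1C[C@H]2C[C@@]13CC[C@]4(C)[C@H](OC(C)=O)CCC(=O)C4=C3C2=O | intermediate
28 | tetracyclic 16-hydroxy-16-methyl enone 13-acetate | CC(C)[C@@H]1C[C@H]2C[C@@]13CC[C@]4(C)[C@H](OC(C)=O)CC[C@@](C)(O)C4=C3C2=O | intermediate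
29 | C19 epimer of 30 | CC(C)[C@@H]1C[C@H]2C[C@@]13CC[C@]4(C)[C@H](O)CC[C@@](C)(O)[C@H]4[C@H]3C2=O | intermediate (not isolated)
30 | saturated tetracyclic 13,16-diol 20-ketone (C13 hydroxyl axial) | CC(C)[C@@H]1C[C@H]2C[C@@]13CC[C@]4(C)[C@H](O)CC[C@@](C)(O)[C@H]4[C@@H]3C2=O | intermediate
31 | 13-bromo-16-hydroxy 20-ketone (20-oxo form of the target) | CC(C)[C@@H]1C[C@H]2C[C@@]13CC[C@]4(C)[C@@H](Br)CC[C@@](C)(O)[C@H]4[C@@H]3C2=O | intermediate
32 | CNP0295684.1 | CC(C)[C@@H]1C[C@H]2C[C@@]13CC[C@]1(C)[C@@H](Br)CC[C@@](C)(O)[C@H]1[C@@H]3[C@H]2O | target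

## Count and risks

Total steps: 22. Longest linear sequence: 21 steps (1 → 32 through steps 1–11 and 13–22; step 12 makes the side fragment 18).

**Step 19.** The methyl nucleophile may add to the C20 carbonyl, or enolise C15, instead of adding cleanly at C16. The fallback sets out from 22 and returns at 28; it installs the methyl group before ring B exists and brings in the oxygen afterwards. Enolisation of 22 with LDA and methylation at C16 (the only α-CH2) gives the C16-methyl ketone F1. Acid treatment as in step 17 leads, through the diketone F2 and the ketol F3, to the C16-methyl enone F4. TMSOTf/Et3N converts this into the silyl dienol ether F5 (C20(OSiMe3)=C19–C18=C16). Buffered mCPBA then oxidises C16 by axial attack syn to the C11 methyl, the course known for 3,5-dienol ethers of 4-en-3-ones, and gives 28.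

**Step 21.** Backside attack at the neopentylic C13 may be too slow, so that elimination toward C14, a 1,2-shift from C11 or dehydration of the tertiary C16 carbinol takes over. The fallback sets out from 27 and returns at 31; it introduces bromine before the tertiary alcohol exists. Zn/AcOH reduces the ene-dione to the saturated diketone F6, in which C18 and C19 are both epimerisable and should settle in the trans-B/C, exo-fused arrangement. K2CO3/MeOH removes the acetate to give the hydroxy diketone F7, which carries a single hydroxyl. CBr4/PPh3 gives the bromo diketone F8. MeMgBr/CeCl3 at −78 °C should then add to the C16 ketone (one unbranched α-carbon, axial face blocked by the C11 methyl) rather than to the doubly α-branched C20 ketone, giving 31.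

**Step 20.** The C18 carbanion may expel the C16 oxygen by β-elimination, or be protonated from the hydroxyl-bearing face. The fallback sets out from 28 and returns at 30. Heterogeneous hydrogenation (H2, Rh/Al2O3, EtOAc) should add both hydrogens from the exo, C7-side face, which is also anti to the C11 methyl; this gives the saturated ketone F9 with C18 correct and C19 epimeric. DBU equilibrates C19 through the C20 enol to the exo-fused acetate F10. K2CO3/MeOH removes the acetate and gives 30.

## Further compounds

F1 | step 19 | C16-methyl derivative of 22 (C16 epimers) | CC(C)[C@@H]1C[C@H]2C[C@]1(CC[C@]4(C)[C@H](OC(C)=O)CCC(C)C4=O)CC23OCCO3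
F2 | step 19 | F1 with the C20 ketone unmasked | CC(C)[C@@H]1C[C@H]2C[C@]1(CC[C@]4(C)[C@H](OC(C)=O)CCC(C)C4=O)CC2=O
F3 | step 19 | tetracyclic aldol adduct of F2 (C16, C18, C19 not defined) | CC(C)[C@@H]1C[C@H]2C[C@@]13CC[C@]4(C)[C@H](OC(C)=O)CCC(C)C4(O)C3C2=O
F4 | step 19 | tetracyclic 16-methyl enone 13-acetate | CC(C)[C@@H]1C[C@H]2C[C@@]13CC[C@]4(C)[C@H](OC(C)=O)CCC(C)C4=C3C2=O
F5 | step 19 | trimethylsilyl dienol ether of F4 | CC(C)[C@@H]1C[C@H]2C[C@@]13CC[C@]4(C)[C@H](OC(C)=O)CCC(C)=C4C3=C2O[Si](C)(C)C
F6 | step 21 | saturated tetracyclic 16,20-diketone 13-acetate | CC(C)[C@@H]1C[C@H]2C[C@@]13CC[C@]4(C)[C@H](OC(C)=O)CCC(=O)[C@H]4[C@@H]3C2=O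
F7 | step 21 | saturated 13-hydroxy 16,20-diketone | CC(C)[C@@H]1C[C@H]2C[C@@]13CC[C@]4(C)[C@H](O)CCC(=O)[C@H]4[C@@H]3C2=O
F8 | step 21 | saturated 13-bromo 16,20-diketone | CC(C)[C@@H]1C[C@H]2C[C@@]13CC[C@]4(C)[C@@H](Br)CCC(=O)[C@H]4[C@@H]3C2=O
F9 | step 20 | C19 epimer of the saturated 16-hydroxy-16-methyl 20-ketone 13-acetate | CC(C)[C@@H]1C[C@H]2C[C@@]13CC[C@]4(C)[C@H](OC(C)=O)CC[C@@](C)(O)[C@H]4[C@H]3C2=O
F10 | step 20 | saturated 16-hydroxy-16-methyl 20-ketone 13-acetate | CC(C)[C@@H]1C[C@H]2C[C@@]13CC[C@]4(C)[C@H](OC(C)=O)CC[C@@](C)(O)[C@H]4[C@@H]3C2=O
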